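**Plan**
- Retrosynthesis: the oxirane is cut back to a prenyl alkene, the prenyl–ring B bond to an aryl bromide, and ring C at C4–C4a and O1–C2 to phloroglucinol 9 and the 2-arylacrylic acid 8. Acid 8 goes back to 3-bromo-4,5-dimethoxybenzaldehyde 1 by one-carbon homologation and α-methylenation.
- Enabling feature: ring A bears oxygen at C5, C7 and C8a on a threefold-symmetric benzene ring, so any of its CH carbons can serve as C4a and either flanking hydroxyl as O1. C2 is an unsubstituted CH2 and C3 carries ring B, which is exactly the atom pattern of a 2-arylacrylic acid.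
- Forward order: the ring B acrylic acid is built (steps 1–4), ring C is closed onto ring A in one operation (step 5), the phenols are exchanged to silyl ethers, the prenyl group is coupled to ring B, and the oxirane is the last ring formed.
- Stereochemistry: C3 (S) comes from a ruthenium-catalysed transfer hydrogenation of the racemic isoflavanone with dynamic kinetic resolution; C4 is an alcohol for two steps and is then re-oxidised. The oxirane carbon (R) comes from a Shi epoxidation with the D-fructose-derived ketone, run at the alcohol stage where C3 cannot epimerise.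

Key step: step 5

Assumption: the target SMILES is read as 3S at the chromanone carbon and R at the oxirane CH carbon; the isoflavanone 15 is taken to racemise at C3 under Et3N faster than its slow-reacting enantiomer is reduced.

Step 1
Reactants: 1 3-bromo-4,5-dimethoxybenzaldehyde; 2 methyl (methylsulfinyl)methyl sulfide (FAMSO)
Product: 3 1-bromo-2,3-dimethoxy-5-[2-(methylsulfanyl)-2-(methylsulfinyl)ethenyl]benzene
Conditions: BnMe3N+ OH− (40% in MeOH, cat.), THF, reflux
Reagents that add atoms: none
Why: Knoevenagel-type condensation of the aldehyde with the doubly sulfur-activated methylene of 2 under hydroxide catalysis should give the ketene dithioacetal S-oxide, a masked arylacetic acid at the correct oxidation level.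

Step 2
Reactants: 3 1-bromo-2,3-dimethoxy-5-[2-(methylsulfanyl)-2-(methylsulfinyl)ethenyl]benzene
Product: 4 ethyl 2-(3-bromo-4,5-dimethoxyphenyl)acetate
Conditions: HCl (dry, sat.) in EtOH, 0 °C → rt
Reagents that add atoms: ethanol, CCO
Why: Acid-promoted ethanolysis of the ketene dithioacetal S-oxide (C-protonation, addition of ethanol, Pummerer-type loss of both sulfur groups as dimethyl disulfide) should unveil the ester and complete the one-carbon homologation of the aldehyde.

Step 3
Reactants: 4 ethyl 2-(3-bromo-4,5-dimethoxyphenyl)acetate; 5 formaldehyde (used as paraformaldehyde)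
Product: 7 ethyl 2-(3-bromo-4,5-dimethoxyphenyl)acrylate, via hydroxymethyl ester 6 (not isolated)
Conditions: (CH2O)n, K2CO3, Bu4NI (cat.), toluene, 80 °C
Reagents that add atoms: none
Why: Aldol addition of the ester enolate to formaldehyde under phase-transfer conditions gives the hydroxymethyl ester 6, which should lose water by E1cB elimination to the conjugated acrylate (α-methylenation of an arylacetate).

Step 4
Reactants: 7 ethyl 2-(3-bromo-4,5-dimethoxyphenyl)acrylate
Product: 8 2-(3-bromo-4,5-dimethoxyphenyl)acrylic acid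
Conditions: LiOH·H2O, THF/H2O (3:1), 0 °C → rt; then 1 M HCl, 0 °C
Reagents that add atoms: lithium hydroxide, [Li+].[OH-]
Why: Saponification of the ethyl ester by hydroxide at low temperature should be faster than conjugate addition to the 1,1-disubstituted acrylate, and cold acidification gives the free acid, which is used at once to avoid polymerisation.

Step 5
Reactants: 8 2-(3-bromo-4,5-dimethoxyphenyl)acrylic acid; 9 phloroglucinol
Product: 11 racemic 3-(3-bromo-4,5-dimethoxyphenyl)-5,7-dihydroxychroman-4-one, via aryl vinyl ketone 10 (not isolated)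
Conditions: BF3·OEt2 (neat, excess), 70 °C; then aq. NaOAc, rt
Reagents that add atoms: none
Why: Friedel–Crafts acylation followed by oxa-Michael addition: BF3 turns acid 8 into an acyloxyboron (acylium-like) electrophile that C-acylates the very electron-rich phloroglucinol, directly or by O-acylation and Fries shift, forming C4–C4a and giving vinyl ketone 10. Coordination of boron to the new carbonyl activates the enone, and one of the two equivalent ortho hydroxyls adds to the unsubstituted methylene terminus, forming O1–C2 and closing ring C in a 6-endo-trig mode; the aqueous NaOAc treatment frees the phenols and completes any unfinished closure. The closest known reactions are the acid-mediated annulations of phenols with methacrylic or 3,3-dimethylacrylic acid to chroman-4-ones and the ready closure of 2'-hydroxy-α-methylenedeoxybenzoins to isoflavanones. C3 arises by protonation of the enol and is racemic at this point; it is set in step 9, so no control is needed here. The step needs C-acylation to outrun conjugate C-alkylation at the methylene carbon (which would end in a 3-aryldihydrocoumarin) and Markovnikov hydroarylation; the dehydrating Lewis-acid medium favours the acyl electrophile, the primary β-carbon offers no stabilised cation, and O-complexation of the acid disfavours C-protonation to the α-aryl cation. The threefold symmetry of ring A removes any regiochemical choice, and the deactivated product ketone should resist a second acylation.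

Step 6
Reactants: 11 racemic 3-(3-bromo-4,5-dimethoxyphenyl)-5,7-dihydroxychroman-4-one
Product: 12 racemic 3-(3-bromo-4,5-dihydroxyphenyl)-5,7-dihydroxychroman-4-one
Conditions: BBr3 (excess), CH2Cl2, −78 °C → rt; then MeOH, H2O
Reagents that add atoms: none
Why: Lewis-acid ether cleavage, in which BBr3 coordinates the methoxy oxygens and bromide removes the methyl groups in SN2 fashion, should leave the aryl bromide, the ketone and the slower-reacting ring C aryl alkyl ether intact.

Step 7
Reactants: 12 racemic 3-(3-bromo-4,5-dihydroxyphenyl)-5,7-dihydroxychroman-4-one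
Product: 13 racemic 3-[3-bromo-4,5-bis(tert-butyldimethylsilyloxy)phenyl]-5,7-bis(tert-butyldimethylsilyloxy)chroman-4-one
Conditions: TBSOTf (4.5 equiv), 2,6-lutidine, CH2Cl2, 0 °C → rt
Reagents that add atoms: tert-butyldimethylsilyl trifluoromethanesulfonate (TBSOTf), CC(C)(C)[Si](C)(C)OS(=O)(=O)C(F)(F)F
Why: Silylation of all four phenols with the silyl triflate and a hindered pyridine base, the triflate being needed for the hydrogen-bonded 5-hydroxyl, avoids the C3 alkylation or ring opening that ether formation under carbonate bases would risk.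

Step 8
Reactants: 13 racemic 3-[3-bromo-4,5-bis(tert-butyldimethylsilyloxy)phenyl]-5,7-bis(tert-butyldimethylsilyloxy)chroman-4-one; 14 tributyl(3-methylbut-2-en-1-yl)stannane
Product: 15 racemic 3-[3,4-bis(tert-butyldimethylsilyloxy)-5-(3-methylbut-2-en-1-yl)phenyl]-5,7-bis(tert-butyldimethylsilyloxy)chroman-4-one
Conditions: Pd(PPh3)4 (cat.), toluene, 100 °C
Reagents that add atoms: none
Why: Stille cross-coupling (oxidative addition of the aryl bromide to zerovalent palladium, transmetalation with the prenylstannane, reductive elimination at the less hindered allyl terminus) should give the linear prenyl arene under neutral, fluoride-free conditions that spare the silyl ethers and the enolisable ketone.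

Step 9
Reactants: 15 racemic 3-[3,4-bis(tert-butyldimethylsilyloxy)-5-(3-methylbut-2-en-1-yl)phenyl]-5,7-bis(tert-butyldimethylsilyloxy)chroman-4-one
Product: 16 (3S,4S)-3-[3,4-bis(tert-butyldimethylsilyloxy)-5-(3-methylbut-2-en-1-yl)phenyl]-5,7-bis(tert-butyldimethylsilyloxy)chroman-4-ol (cis)
Conditions: RuCl[(S,S)-TsDPEN](p-cymene) (cat.), HCO2H/Et3N (2:3), EtOAc, 40 °C
Reagents that add atoms: none
Why: Noyori-type asymmetric transfer hydrogenation with dynamic kinetic resolution: Et3N racemises C3 through the enol faster than reduction, the (S,S)-configured catalyst delivers hydride to the carbonyl face that gives the 4S alcohol and does so anti to the 3-aryl group, so the cis-(3S,4S) alcohol should form preferentially and C3 is thereby set as S, while the amine-rich medium protects the acid-sensitive benzylic alcohol and the alkene is not touched.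

Step 10
Reactants: 16 (3S,4S)-3-[3,4-bis(tert-butyldimethylsilyloxy)-5-(3-methylbut-2-en-1-yl)phenyl]-5,7-bis(tert-butyldimethylsilyloxy)chroman-4-ol
Product: 17 (3S,4S)-3-[3,4-bis(tert-butyldimethylsilyloxy)-5-{[(2R)-3,3-dimethyloxiran-2-yl]methyl}phenyl]-5,7-bis(tert-butyldimethylsilyloxy)chroman-4-ol
Conditions: 1,2:4,5-di-O-isopropylidene-β-D-erythro-2,3-hexodiulo-2,6-pyranose (D-fructose-derived Shi ketone, 0.3 equiv), Oxone (2KHSO5·KHSO4·K2SO4), K2CO3, Bu4NHSO4 (cat.), MeCN/CH2(OMe)2–aq. Na2B4O7/Na2EDTA (pH ca. 10.5), 0 °C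
Reagents that add atoms: potassium peroxymonosulfate (active salt of Oxone), [K+].[O-]S(=O)(=O)OO
Why: Shi epoxidation, in which the chiral dioxirane formed from the ketone and KHSO5 transfers oxygen to the trisubstituted prenyl alkene through a spiro transition state, should give the R configuration at the oxirane CH carbon under reagent control independent of the remote C3 and C4 centres, and with C4 held as an alcohol C3 cannot epimerise at the basic pH.

Step 11
Reactants: 17 (3S,4S)-3-[3,4-bis(tert-butyldimethylsilyloxy)-5-{[(2R)-3,3-dimethyloxiran-2-yl]methyl}phenyl]-5,7-bis(tert-butyldimethylsilyloxy)chroman-4-ol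
Product: 18 (3S)-3-[3,4-bis(tert-butyldimethylsilyloxy)-5-{[(2R)-3,3-dimethyloxiran-2-yl]methyl}phenyl]-5,7-bis(tert-butyldimethylsilyloxy)chroman-4-one
Conditions: Dess–Martin periodinane, pyridine, CH2Cl2, 0 °C → rt
Reagents that add atoms: none
Why: Dess–Martin oxidation of the benzylic alcohol under pyridine buffering should return the C4 ketone without the acid that would open the oxirane or the base that would epimerise C3.

Step 12
Reactants: 18 (3S)-3-[3,4-bis(tert-butyldimethylsilyloxy)-5-{[(2R)-3,3-dimethyloxiran-2-yl]methyl}phenyl]-5,7-bis(tert-butyldimethylsilyloxy)chroman-4-one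
Product: 19 (3S)-3-(3,4-dihydroxy-5-{[(2R)-3,3-dimethyloxiran-2-yl]methyl}phenyl)-5,7-dihydroxychroman-4-one (CNP0197974.1)
Conditions: Bu4NF/AcOH (1:1, excess), THF, 0 °C; pH 7 phosphate buffer work-up, chromatography on neutral support
Reagents that add atoms: none
Why: Fluoride-mediated cleavage of the four aryl Si–O bonds in an acetic acid buffer keeps each liberated phenol protonated, so neither attack of the hydroxyl ortho to the side chain on the oxirane nor enolisation at C3 should compete.

**Compound list**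
1 | 3-bromo-4,5-dimethoxybenzaldehyde | COc1cc(C=O)cc(Br)c1OC | starting material
2 | methyl (methylsulfinyl)methyl sulfide (FAMSO) | CSCS(C)=O | starting material
3 | 1-bromo-2,3-dimethoxy-5-[2-(methylsulfanyl)-2-(methylsulfinyl)ethenyl]benzene (racemic at sulfur, alkene geometry immaterial) | COc1cc(C=C(SC)S(C)=O)cc(Br)c1OC | intermediate
4 | ethyl 2-(3-bromo-4,5-dimethoxyphenyl)acetate | CCOC(=O)Cc1cc(Br)c(OC)c(OC)c1 | intermediate
5 | formaldehyde (used as paraformaldehyde) | C=O | starting material
6 | ethyl 2-(3-bromo-4,5-dimethoxyphenyl)-3-hydroxypropanoate (racemic, not isolated) | CCOC(=O)C(CO)c1cc(Br)c(OC)c(OC)c1 | intermediate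
7 | ethyl 2-(3-bromo-4,5-dimethoxyphenyl)acrylate | CCOC(=O)C(=C)c1cc(Br)c(OC)c(OC)c1 | intermediate
8 | 2-(3-bromo-4,5-dimethoxyphenyl)acrylic acid | C=C(C(=O)O)c1cc(Br)c(OC)c(OC)c1 | intermediate
9 | phloroglucinol (benzene-1,3,5-triol) | Oc1cc(O)cc(O)c1 | starting material
10 | 2-(3-bromo-4,5-dimethoxyphenyl)-1-(2,4,6-trihydroxyphenyl)prop-2-en-1-one (not isolated) | C=C(C(=O)c1c(O)cc(O)cc1O)c1cc(Br)c(OC)c(OC)c1 | intermediate
11 | racemic 3-(3-bromo-4,5-dimethoxyphenyl)-5,7-dihydroxychroman-4-one | O=C1c2c(O)cc(O)cc2OCC1c1cc(Br)c(OC)c(OC)c1 | intermediate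
12 | racemic 3-(3-bromo-4,5-dihydroxyphenyl)-5,7-dihydroxychroman-4-one | O=C1c2c(O)cc(O)cc2OCC1c1cc(Br)c(O)c(O)c1 | intermediate
13 | racemic 3-[3-bromo-4,5-bis(tert-butyldimethylsilyloxy)phenyl]-5,7-bis(tert-butyldimethylsilyloxy)chroman-4-one | O=C1c2c(O[Si](C)(C)C(C)(C)C)cc(O[Si](C)(C)C(C)(C)C)cc2OCC1c1cc(Br)c(O[Si](C)(C)C(C)(C)C)c(O[Si](C)(C)C(C)(C)C)c1 | intermediate
14 | tributyl(3-methylbut-2-en-1-yl)stannane | CC(C)=CC[Sn](CCCC)(CCCC)CCCC | starting material
15 | racemic 3-[3,4-bis(tert-butyldimethylsilyloxy)-5-(3-methylbut-2-en-1-yl)phenyl]-5,7-bis(tert-butyldimethylsilyloxy)chroman-4-one | CC(C)=CCc1cc(C2COc3cc(O[Si](C)(C)C(C)(C)C)cc(O[Si](C)(C)C(C)(C)C)c3C2=O)cc(O[Si](C)(C)C(C)(C)C)c1O[Si](C)(C)C(C)(C)C | intermediate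
16 | (3S,4S)-3-[3,4-bis(tert-butyldimethylsilyloxy)-5-(3-methylbut-2-en-1-yl)phenyl]-5,7-bis(tert-butyldimethylsilyloxy)chroman-4-ol | CC(C)=CCc1cc([C@H]2COc3cc(O[Si](C)(C)C(C)(C)C)cc(O[Si](C)(C)C(C)(C)C)c3[C@H]2O)cc(O[Si](C)(C)C(C)(C)C)c1O[Si](C)(C)C(C)(C)C | intermediate
17 | (3S,4S)-3-[3,4-bis(tert-butyldimethylsilyloxy)-5-{[(2R)-3,3-dimethyloxiran-2-yl]methyl}phenyl]-5,7-bis(tert-butyldimethylsilyloxy)chroman-4-ol | CC1(C)O[C@@H]1Cc1cc([C@H]2COc3cc(O[Si](C)(C)C(C)(C)C)cc(O[Si](C)(C)C(C)(C)C)c3[C@H]2O)cc(O[Si](C)(C)C(C)(C)C)c1O[Si](C)(C)C(C)(C)C | intermediate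
18 | (3S)-3-[3,4-bis(tert-butyldimethylsilyloxy)-5-{[(2R)-3,3-dimethyloxiran-2-yl]methyl}phenyl]-5,7-bis(tert-butyldimethylsilyloxy)chroman-4-one | CC1(C)O[C@@H]1Cc1cc([C@H]2COc3cc(O[Si](C)(C)C(C)(C)C)cc(O[Si](C)(C)C(C)(C)C)c3C2=O)cc(O[Si](C)(C)C(C)(C)C)c1O[Si](C)(C)C(C)(C)C | intermediate
19 | (3S)-3-(3,4-dihydroxy-5-{[(2R)-3,3-dimethyloxiran-2-yl]methyl}phenyl)-5,7-dihydroxychroman-4-one | CC1(C)O[C@@H]1Cc1cc([C@H]2COc3cc(O)cc(O)c3C2=O)cc(O)c1O | target

Total step count: 12
Longest linear sequence: 12 steps (1 → 19); 2, 5, 9 and 14 enter as purchased reagents.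

**Steps most likely to fail**

Step 5. Conjugate C-alkylation of phloroglucinol at the methylene carbon followed by lactonisation, Markovnikov hydroarylation through the α-aryl cation, or oligomerisation of the acrylic acid may outrun C-acylation. The fallback builds ring C from an arylacetic acid and a separate one-carbon unit. It sets out from 4: saponification (LiOH, THF/H2O; then HCl) gives 2-(3-bromo-4,5-dimethoxyphenyl)acetic acid F1. Acylation of 9 with F1 in BF3·OEt2 at 80 °C gives the deoxybenzoin 2-(3-bromo-4,5-dimethoxyphenyl)-1-(2,4,6-trihydroxyphenyl)ethan-1-one F2. In the same medium, DMF and MeSO2Cl formylate and cyclise F2 to the isoflavone 3-(3-bromo-4,5-dimethoxyphenyl)-5,7-dihydroxy-4H-chromen-4-one F3. BBr3 demethylation gives 3-(3-bromo-4,5-dihydroxyphenyl)-5,7-dihydroxy-4H-chromen-4-one F4, and TBSOTf/2,6-lutidine gives the tetrasilyl isoflavone 3-[3-bromo-4,5-bis(tert-butyldimethylsilyloxy)phenyl]-5,7-bis(tert-butyldimethylsilyloxy)-4H-chromen-4-one F5. Conjugate reduction of F5 with LiBH(s-Bu)3 in THF at −78 °C and protonation of the enolate returns to the route at 13.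

Step 9. The ketone, flanked by the 5-silyloxy group and the 3-aryl group, may be reduced too slowly for the racemisation-coupled selection to operate, the peri silyl ether may be lost in the formate medium, or the electron-rich benzylic alcohol may ionise and eliminate to the isoflav-3-ene. The fallback replaces asymmetric catalysis by resolution. It sets out from 15: LiBH(s-Bu)3 in THF at −78 °C (hydride anti to the aryl group, non-acidic work-up) should give the racemic cis alcohol, that is 16 together with its enantiomer (3R,4R)-3-[3,4-bis(tert-butyldimethylsilyloxy)-5-(3-methylbut-2-en-1-yl)phenyl]-5,7-bis(tert-butyldimethylsilyloxy)chroman-4-ol F6. Preparative chromatography on a cellulose tris(3,5-dimethylphenylcarbamate) stationary phase separates the two; F6 is not carried on, and the route is rejoined at 16.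

Step 12. During a slow cleavage of the hindered silyl ether next to the side chain, the freed hydroxyl may open the oxirane intramolecularly, or C3 may epimerise under the fluoride medium. The fallback releases that phenol by neutral solvolysis of an acetate instead of by fluoride, and introduces the oxirane only after the silyl groups are gone. It sets out from 16: Dess–Martin oxidation (pyridine, CH2Cl2) gives (3S)-3-[3,4-bis(tert-butyldimethylsilyloxy)-5-(3-methylbut-2-en-1-yl)phenyl]-5,7-bis(tert-butyldimethylsilyloxy)chroman-4-one F7. Bu4NF/AcOH in THF at 0 °C, uncritical in the absence of an oxirane, gives (3S)-3-[3,4-dihydroxy-5-(3-methylbut-2-en-1-yl)phenyl]-5,7-dihydroxychroman-4-one F8. Ac2O/pyridine gives the tetraacetate (3S)-3-[3,4-diacetoxy-5-(3-methylbut-2-en-1-yl)phenyl]-5,7-diacetoxychroman-4-one F9. Shi epoxidation of F9 with the same D-fructose-derived ketone, run under the lower-pH protocol (pH about 8, stoichiometric ketone, 0 °C) at which aryl acetates and C3 are expected to hold, gives (3S)-3-(3,4-diacetoxy-5-{[(2R)-3,3-dimethyloxiran-2-yl]methyl}phenyl)-5,7-diacetoxychroman-4-one F10. Deacetylation of F10 with NH4OAc in aqueous MeOH at rt returns to the route at 19.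

**Further compounds**
F1 | step 5 | 2-(3-bromo-4,5-dimethoxyphenyl)acetic acid | OC(=O)Cc1cc(Br)c(OC)c(OC)c1
F2 | step 5 | 2-(3-bromo-4,5-dimethoxyphenyl)-1-(2,4,6-trihydroxyphenyl)ethan-1-one | O=C(Cc1cc(Br)c(OC)c(OC)c1)c1c(O)cc(O)cc1O
F3 | step 5 | 3-(3-bromo-4,5-dimethoxyphenyl)-5,7-dihydroxy-4H-chromen-4-one | O=c1c(-c2cc(Br)c(OC)c(OC)c2)coc2cc(O)cc(O)c12
F4 | step 5 | 3-(3-bromo-4,5-dihydroxyphenyl)-5,7-dihydroxy-4H-chromen-4-one | O=c1c(-c2cc(Br)c(O)c(O)c2)coc2cc(O)cc(O)c12
F5 | step 5 | 3-[3-bromo-4,5-bis(tert-butyldimethylsilyloxy)phenyl]-5,7-bis(tert-butyldimethylsilyloxy)-4H-chromen-4-one | O=c1c(-c2cc(Br)c(O[Si](C)(C)C(C)(C)C)c(O[Si](C)(C)C(C)(C)C)c2)coc2cc(O[Si](C)(C)C(C)(C)C)cc(O[Si](C)(C)C(C)(C)C)c12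
F6 | step 9 | (3R,4R)-3-[3,4-bis(tert-butyldimethylsilyloxy)-5-(3-methylbut-2-en-1-yl)phenyl]-5,7-bis(tert-butyldimethylsilyloxy)chroman-4-ol | CC(C)=CCc1cc([C@@H]2COc3cc(O[Si](C)(C)C(C)(C)C)cc(O[Si](C)(C)C(C)(C)C)c3[C@@H]2O)cc(O[Si](C)(C)C(C)(C)C)c1O[Si](C)(C)C(C)(C)C
F7 | step 12 | (3S)-3-[3,4-bis(tert-butyldimethylsilyloxy)-5-(3-methylbut-2-en-1-yl)phenyl]-5,7-bis(tert-butyldimethylsilyloxy)chroman-4-one | CC(C)=CCc1cc([C@H]2COc3cc(O[Si](C)(C)C(C)(C)C)cc(O[Si](C)(C)C(C)(C)C)c3C2=O)cc(O[Si](C)(C)C(C)(C)C)c1O[Si](C)(C)C(C)(C)C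
F8 | step 12 | (3S)-3-[3,4-dihydroxy-5-(3-methylbut-2-en-1-yl)phenyl]-5,7-dihydroxychroman-4-one | CC(C)=CCc1cc([C@H]2COc3cc(O)cc(O)c3C2=O)cc(O)c1O
F9 | step 12 | (3S)-3-[3,4-diacetoxy-5-(3-methylbut-2-en-1-yl)phenyl]-5,7-diacetoxychroman-4-one | CC(C)=CCc1cc([C@H]2COc3cc(OC(C)=O)cc(OC(C)=O)c3C2=O)cc(OC(C)=O)c1OC(C)=O
F10 | step 12 | (3S)-3-(3,4-diacetoxy-5-{[(2R)-3,3-dimethyloxiran-2-yl]methyl}phenyl)-5,7-diacetoxychroman-4-one | CC1(C)O[C@@H]1Cc1cc([C@H]2COc3cc(OC(C)=O)cc(OC(C)=O)c3C2=O)cc(OC(C)=O)c1OC(C)=O
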